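**Retrosynthetic overview**

1. The target is read as (2S,3S,2''S,3''S): two 2,3-cis flavanones joined C3–C3''. The last step is hydrogenolysis of the five benzyl ethers of 11.
2. Key disconnection: both pyranone rings (ring C and ring C'') are opened at O1–C2 and O1''–C2'' to the achiral, acyclic (E,E)-2,3-diaroyl-1,4-diarylbuta-1,3-diene 9. Rings C and C'' are the only rings made in the route, and both form in step 6.
3. Enabling feature: the 1,4-diketone C4(=O)–C3–C3''–C4''(=O), with each carbonyl on a ring A that carries an ortho hydroxyl (future O1, O1'') and each α-carbon carrying a benzylic carbon (C2, C2''). At the diene oxidation level C2 and C2'' are β-carbons 6-endo to those oxygens, and C3 and C3'' pass through enols, so their configuration is set by protonation.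
4. Diene 9 comes from the symmetric 1,4-diketone 4 by two successive aldol condensations (4-methoxybenzaldehyde, then 4-(benzyloxy)benzaldehyde), which is where ring B and ring B'' are told apart. Diketone 4 comes from oxidative enolate dimerisation of two molecules of the protected phloroacetophenone 2, which makes the C3–C3'' bond.

Key step: step 6

Assumption: the quinidine-derived pseudoenantiomer of the bifunctional thiourea is taken to give the 2S sense at both benzylic carbons; if the sense proves opposite, the quinine-derived pseudoenantiomer replaces it and nothing else changes.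

**Route**

Step 1
Reactants: 1 1-[2,4-bis(benzyloxy)-6-hydroxyphenyl]ethan-1-one
Product: 2 1-[2,4-bis(benzyloxy)-6-(methoxymethoxy)phenyl]ethan-1-one
Conditions: NaH, MOMCl, DMF, 0 °C → rt
Reagents that add atoms: chloromethyl methyl ether, COCCl
Why: Williamson ether synthesis, in which NaH deprotonates the chelated ortho-phenol irreversibly and the phenoxide is alkylated by the reactive α-chloro ether, masking the future ring oxygen as an acetal that survives the basic steps and can later be removed without touching benzyl ethers.

Step 2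
Reactants: 2 1-[2,4-bis(benzyloxy)-6-(methoxymethoxy)phenyl]ethan-1-one
Product: 4 1,4-bis[2,4-bis(benzyloxy)-6-(methoxymethoxy)phenyl]butane-1,4-dione, via lithium enolate 3 (not isolated)
Conditions: LiN(iPr)2 (1.1 equiv), THF, −78 °C; then CuCl2 (1.1 equiv), DMF, −78 °C → rt; two molecules of 2 are consumed per molecule of 4
Reagents that add atoms: 1-[2,4-bis(benzyloxy)-6-(methoxymethoxy)phenyl]ethan-1-one (the second molecule of 2), CC(=O)c1c(OCOC)cc(OCc2ccccc2)cc1OCc1ccccc1
Why: Oxidative homocoupling of a ketone lithium enolate with CuCl2, in which two molecules of the enolate 3 of the hindered, non-self-condensing 2,6-dioxygenated aryl methyl ketone are joined at their α-carbons through one-electron oxidation by divalent copper to give the symmetric 1,4-diketone, creating the future C3–C3'' bond.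

Step 3
Reactants: 4 1,4-bis[2,4-bis(benzyloxy)-6-(methoxymethoxy)phenyl]butane-1,4-dione; 5 4-methoxybenzaldehyde
Product: 6 (2E)-1,4-bis[2,4-bis(benzyloxy)-6-(methoxymethoxy)phenyl]-2-[(4-methoxyphenyl)methylidene]butane-1,4-dione
Conditions: KOH, EtOH/THF, 0 °C → rt (4 in threefold excess and recovered, 5 added slowly)
Reagents that add atoms: none
Why: Claisen–Schmidt condensation, in which the non-enolisable aldehyde adds to the enolate of one of the two equivalent methylene groups and E1cB loss of water gives the conjugated (E)-arylidene ketone (aryl trans to the aroyl group), the excess of 4 and slow addition of 5 holding the reaction at mono-condensation.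

Step 4
Reactants: 6 (2E)-1,4-bis[2,4-bis(benzyloxy)-6-(methoxymethoxy)phenyl]-2-[(4-methoxyphenyl)methylidene]butane-1,4-dione; 7 4-(benzyloxy)benzaldehyde
Product: 8 (2E,3E)-1,4-bis[2,4-bis(benzyloxy)-6-(methoxymethoxy)phenyl]-2-{[4-(benzyloxy)phenyl]methylidene}-3-[(4-methoxyphenyl)methylidene]butane-1,4-dione
Conditions: KOH, EtOH/THF, rt (7 in excess)
Reagents that add atoms: none
Why: Second Claisen–Schmidt condensation, in which the remaining methylene, flanked by the carbonyl and the arylidene-bearing carbon and therefore readily enolised, condenses with the second aldehyde to the thermodynamic (E,E)-diene and so fixes the methoxyphenyl and benzyloxyphenyl groups on different halves.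

Step 5
Reactants: 8 (2E,3E)-1,4-bis[2,4-bis(benzyloxy)-6-(methoxymethoxy)phenyl]-2-{[4-(benzyloxy)phenyl]methylidene}-3-[(4-methoxyphenyl)methylidene]butane-1,4-dione
Product: 9 (2E,3E)-1,4-bis[2,4-bis(benzyloxy)-6-hydroxyphenyl]-2-{[4-(benzyloxy)phenyl]methylidene}-3-[(4-methoxyphenyl)methylidene]butane-1,4-dione
Conditions: p-TsOH·H2O (cat.), MeOH/CH2Cl2, rt
Reagents that add atoms: none
Why: Acid-catalysed acetal exchange (methoxymethyl ether cleavage), in which the two acetals ortho to the carbonyl groups are transferred to methanol at room temperature, where benzyl ethers, the aryl methyl ether and the enones persist and acid-mediated ring closure of the hindered 2'-hydroxy enones is slow.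

Step 6
Reactants: 9 (2E,3E)-1,4-bis[2,4-bis(benzyloxy)-6-hydroxyphenyl]-2-{[4-(benzyloxy)phenyl]methylidene}-3-[(4-methoxyphenyl)methylidene]butane-1,4-dione
Product: 11 (2S,3S)-5,7-bis(benzyloxy)-3-{(2S,3S)-5,7-bis(benzyloxy)-2-[4-(benzyloxy)phenyl]-4-oxo-3,4-dihydro-2H-chromen-3-yl}-2-(4-methoxyphenyl)-2,3-dihydro-4H-chromen-4-one, via monocyclised flavanone 10 (not isolated)
Conditions: thiourea from 9-amino-9-deoxy-epi-quinidine and 3,5-bis(trifluoromethyl)phenyl isothiocyanate (20 mol %), toluene, 0 °C
Reagents that add atoms: none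
Why: Proposed new method: the quinuclidine nitrogen of the bifunctional catalyst takes up the proton of one ring A hydroxyl while the thiourea binds the neighbouring enone carbonyl, the phenoxide oxygen adds to the benzylic β-carbon in a 6-endo-trig oxa-Michael addition, the enol(ate) is protonated at the α-carbon by the ammonium ion, and the same sequence repeats on the second 2'-hydroxy enone of 10, so that O1–C2, O1''–C2'' and both pyranone rings form in one operation. The closest known reaction type is the amine–thiourea-catalysed asymmetric cyclisation of 2'-hydroxychalcones to flavanones, together with the base-mediated closure of α-substituted 2'-hydroxychalcones to 3-substituted flavanones; what has not been shown is the twofold, catalyst-controlled closure of an unactivated, α-branched bis-enone with kinetic control at both α-carbons. C2 and C2'' are set by the catalyst, which selects the same enantiotopic face of each of the two nearly equivalent enones, so the (2S,2''S) product needs no induction between the halves, its enantiomer requires two errors, and the (2S,2''R) isomer is a separable diastereomer. C3 and C3'' are set by kinetic protonation of each cyclic enol(ate) on the face opposite the adjacent 2-aryl group, which sits pseudoaxial to avoid allylic strain with the C3 substituent, and this places H3 trans to the aryl group and gives the 2,3-cis relationship in both rings. The step needs 6-endo closure rather than attack of a phenol on the remote enone (seven-membered ring), α- rather than γ-protonation of the cross-conjugated dienolate, and no later equilibration of the cis centres; these are secured by the ortho placement of each hydroxyl on its own aroyl group, by protonation with a weak ammonium acid at low temperature in an apolar solvent, and by the benzyloxy group ortho to each carbonyl, which shifts the chalcone–flavanone equilibrium to the closed side so that mild conditions suffice.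

Step 7
Reactants: 11 (2S,3S)-5,7-bis(benzyloxy)-3-{(2S,3S)-5,7-bis(benzyloxy)-2-[4-(benzyloxy)phenyl]-4-oxo-3,4-dihydro-2H-chromen-3-yl}-2-(4-methoxyphenyl)-2,3-dihydro-4H-chromen-4-one
Product: 12 sikokianin A
Conditions: H2 (1 atm), 10% Pd/C, EtOAc/MeOH, rt
Reagents that add atoms: none
Why: Catalytic hydrogenolysis of O-benzyl ethers, in which the five benzyl groups are removed on Pd/C under neutral conditions that neither enolise C3/C3'' nor open the pyranone rings, while the aryl methyl ether, the ketones and the four stereocentres are left as they are.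

**Compound list**

1 | 1-[2,4-bis(benzyloxy)-6-hydroxyphenyl]ethan-1-one | CC(=O)c1c(O)cc(OCc2ccccc2)cc1OCc1ccccc1 | starting material
2 | 1-[2,4-bis(benzyloxy)-6-(methoxymethoxy)phenyl]ethan-1-one | CC(=O)c1c(OCOC)cc(OCc2ccccc2)cc1OCc1ccccc1 | intermediate
3 | lithium enolate of 2 | [Li+].[O-]C(=C)c1c(OCOC)cc(OCc2ccccc2)cc1OCc1ccccc1 | intermediate
4 | 1,4-bis[2,4-bis(benzyloxy)-6-(methoxymethoxy)phenyl]butane-1,4-dione | O=C(CCC(=O)c1c(OCOC)cc(OCc2ccccc2)cc1OCc1ccccc1)c1c(OCOC)cc(OCc2ccccc2)cc1OCc1ccccc1 | intermediate
5 | 4-methoxybenzaldehyde | COc1ccc(C=O)cc1 | starting material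
6 | (2E)-1,4-bis[2,4-bis(benzyloxy)-6-(methoxymethoxy)phenyl]-2-[(4-methoxyphenyl)methylidene]butane-1,4-dione | COc1ccc(cc1)/C=C(/C(=O)c1c(OCOC)cc(OCc2ccccc2)cc1OCc1ccccc1)CC(=O)c1c(OCOC)cc(OCc2ccccc2)cc1OCc1ccccc1 | intermediate
7 | 4-(benzyloxy)benzaldehyde | O=Cc1ccc(OCc2ccccc2)cc1 | starting material
8 | (2E,3E)-1,4-bis[2,4-bis(benzyloxy)-6-(methoxymethoxy)phenyl]-2-{[4-(benzyloxy)phenyl]methylidene}-3-[(4-methoxyphenyl)methylidene]butane-1,4-dione | COc1ccc(cc1)/C=C(/C(=O)c1c(OCOC)cc(OCc2ccccc2)cc1OCc1ccccc1)C(=C\c1ccc(OCc2ccccc2)cc1)/C(=O)c1c(OCOC)cc(OCc2ccccc2)cc1OCc1ccccc1 | intermediate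
9 | (2E,3E)-1,4-bis[2,4-bis(benzyloxy)-6-hydroxyphenyl]-2-{[4-(benzyloxy)phenyl]methylidene}-3-[(4-methoxyphenyl)methylidene]butane-1,4-dione | COc1ccc(cc1)/C=C(/C(=O)c1c(O)cc(OCc2ccccc2)cc1OCc1ccccc1)C(=C\c1ccc(OCc2ccccc2)cc1)/C(=O)c1c(O)cc(OCc2ccccc2)cc1OCc1ccccc1 | intermediate
10 | monocyclised flavanone: (2S,3S)-5,7-bis(benzyloxy)-3-{(1E)-3-[2,4-bis(benzyloxy)-6-hydroxyphenyl]-1-[4-(benzyloxy)phenyl]-3-oxoprop-1-en-2-yl}-2-(4-methoxyphenyl)-2,3-dihydro-4H-chromen-4-one | COc1ccc([C@H]2Oc3cc(OCc4ccccc4)cc(OCc4ccccc4)c3C(=O)[C@H]2C(=C\c2ccc(OCc3ccccc3)cc2)/C(=O)c2c(O)cc(OCc3ccccc3)cc2OCc2ccccc2)cc1 | intermediate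
11 | (2S,3S)-5,7-bis(benzyloxy)-3-{(2S,3S)-5,7-bis(benzyloxy)-2-[4-(benzyloxy)phenyl]-4-oxo-3,4-dihydro-2H-chromen-3-yl}-2-(4-methoxyphenyl)-2,3-dihydro-4H-chromen-4-one (penta-O-benzylsikokianin A) | COc1ccc([C@H]2Oc3cc(OCc4ccccc4)cc(OCc4ccccc4)c3C(=O)[C@H]2[C@@H]2C(=O)c3c(OCc4ccccc4)cc(OCc4ccccc4)cc3O[C@@H]2c2ccc(OCc3ccccc3)cc2)cc1 | intermediate
12 | sikokianin A: (2S,3S)-3-[(2S,3S)-5,7-dihydroxy-2-(4-hydroxyphenyl)-4-oxo-3,4-dihydro-2H-chromen-3-yl]-5,7-dihydroxy-2-(4-methoxyphenyl)-2,3-dihydro-4H-chromen-4-one | COc1ccc([C@H]2Oc3cc(O)cc(O)c3C(=O)[C@H]2[C@@H]2C(=O)c3c(O)cc(O)cc3O[C@@H]2c2ccc(O)cc2)cc1 | target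

**Step count and risks**

Total step count: 7. Longest linear sequence: 7 steps (1 → 12).

Steps most likely to fail:

1. Step 6. The catalyst may discriminate poorly between the faces of the unactivated, α-branched enones, which would give the enantiomer and the (2S,2''R) diastereomer, and the kinetically set C3/C3'' centres may partly equilibrate to the trans arrangement. The fallback sets out from 9 and comes back at 11. Compound 9 would be closed without stereocontrol (NaOAc, EtOH, reflux) to the stereoisomer mixture of the pentabenzyl biflavanone F1. Soft enolisation (TMSOTf, Et3N, CH2Cl2, −78 → 0 °C) would convert it into the bis(trimethylsilyl enol ether) F2, which erases C3 and C3'' but keeps C2 and C2''. Protonolysis at −78 °C (Bu4NF/AcOH, THF) should deliver hydrogen anti to each 2-aryl group and give the cis,cis isomers. The pair with like configuration at C2/C2'' would be separated from the meso-like isomer on silica and resolved on a chiral stationary phase to give 11.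

2. Step 3. Condensation may run on to the second methylene, because the mono-arylidene product is more acidic than 4, which would consume the aldehyde in a symmetric bis-condensation. The fallback sets out from 4 and comes back at 6. One equivalent of LiN(SiMe3)2 (THF, −78 °C) would form the mono-enolate of 4 irreversibly, and addition of 5 followed by a cold quench would give the aldol adduct F3 as a diastereomer mixture with the second methylene untouched. Mesylation and elimination (MsCl, Et3N, then DBU, CH2Cl2) would then give 6.

3. Step 2. α-Chlorination of the enolate by CuCl2 may compete, and coupling at the hindered ketone may be incomplete. The fallback sets out from 2 and comes back at 4, replacing the oxidative coupling by a polar bond formation. Lithium enolate 3 would be brominated with NBS at −78 °C to the 2-bromo ketone F4, and a second portion of 3 would be alkylated by F4 (SN2 at the phenacyl-type carbon, THF, −78 → 0 °C) to give 4.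

Further compounds
F1 | step 6 | 5,7-bis(benzyloxy)-3-{5,7-bis(benzyloxy)-2-[4-(benzyloxy)phenyl]-4-oxo-3,4-dihydro-2H-chromen-3-yl}-2-(4-methoxyphenyl)-2,3-dihydro-4H-chromen-4-one, mixture of stereoisomers | COc1ccc(C2Oc3cc(OCc4ccccc4)cc(OCc4ccccc4)c3C(=O)C2C2C(=O)c3c(OCc4ccccc4)cc(OCc4ccccc4)cc3OC2c2ccc(OCc3ccccc3)cc2)cc1
F2 | step 6 | bis(trimethylsilyl enol ether) of F1, mixture of C2/C2'' stereoisomers | COc1ccc(C2Oc3cc(OCc4ccccc4)cc(OCc4ccccc4)c3C(O[Si](C)(C)C)=C2C2=C(O[Si](C)(C)C)c3c(OCc4ccccc4)cc(OCc4ccccc4)cc3OC2c2ccc(OCc3ccccc3)cc2)cc1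
F3 | step 3 | 1,4-bis[2,4-bis(benzyloxy)-6-(methoxymethoxy)phenyl]-2-[hydroxy(4-methoxyphenyl)methyl]butane-1,4-dione, mixture of diastereomers | COc1ccc(cc1)C(O)C(CC(=O)c1c(OCOC)cc(OCc2ccccc2)cc1OCc1ccccc1)C(=O)c1c(OCOC)cc(OCc2ccccc2)cc1OCc1ccccc1
F4 | step 2 | 1-[2,4-bis(benzyloxy)-6-(methoxymethoxy)phenyl]-2-bromoethan-1-one | BrCC(=O)c1c(OCOC)cc(OCc2ccccc2)cc1OCc1ccccc1
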